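**Plan**
1. After removal of four MOM groups, the retrosynthesis cuts the side-chain C=C (Wittig) and the aryl ketone C–C bond (aryllithium on a lactone). This ties the acyl carbon, C1, C2 and the two proximal side-chain carbons of the cyclohexene through one oxygen into a cis-fused δ-lactone.
2. The C4–H bond (vinyl triflate reduction) and the C6–aryl bond (conjugate arylation) are cut next, leaving an enone with its ketone at C4. The ring bonds C2–C3 and C1–C6 are then cut together in a Diels–Alder sense.
3. Enabling feature: the cis C1/C2 pair maps onto the cis C3=C4 alkene of 5,6-dihydro-2H-pyran-2-one. Ring carbons C3(methyl)–C4–C5–C6 map onto a 1-amino-3-siloxypenta-1,3-diene whose C4 oxygen and C6 amine leave an enone that relays stereochemistry to C6.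
4. Forward: chiral diene (3 steps), cycloaddition onto the preformed lactone ring with loss of the amine, arylation, ring alkene by triflation and reduction, lactone opening by the phloroglucinol aryllithium, oxidation, Wittig completion of the prenyl group, deprotection.
5. Stereochemistry: C1/C2 cis from the lactone alkene; absolute sense from the (2R,5R)-2,5-diphenylpyrrolidine auxiliary on the diene; C6 from anti (convex-face) conjugate addition.

Key step: step 4

Assumption: in step 4 the lactone adds endo to the diene face opposite the phenyl group on the pyrrolidine carbon lying syn to C2–H of the diene, which for the (2R,5R) auxiliary gives the (4aR,8aS) enone 9; if the opposite facial sense operated, the (2S,5S) amine would be used in step 2 with no other change.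

Step 1
Reactants: 1 pent-1-yn-3-ol (racemic)
Product: 2 pent-1-yn-3-one
Conditions: IBX, EtOAc, 75 °C
Reagents that add atoms: none
Why: Hypervalent-iodine oxidation of a secondary propargylic alcohol should give the ynone without touching the terminal alkyne; the only stereocenter is removed.

Step 2
Reactants: 2 pent-1-yn-3-one; 3 (2R,5R)-2,5-diphenylpyrrolidine
Product: 4 (E)-1-[(2R,5R)-2,5-diphenylpyrrolidin-1-yl]pent-1-en-3-one
Conditions: CH2Cl2, 0 °C to rt
Reagents that add atoms: none
Why: Aza-Michael addition of the secondary amine to the ynone should give the vinylogous amide with the thermodynamically preferred (E) geometry; the two stereocenters of 3 are carried over unchanged.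

Step 3
Reactants: 4 (E)-1-[(2R,5R)-2,5-diphenylpyrrolidin-1-yl]pent-1-en-3-one
Product: 5 (2R,5R)-1-[(1E,3Z)-3-{[tert-butyl(dimethyl)silyl]oxy}penta-1,3-dien-1-yl]-2,5-diphenylpyrrolidine
Conditions: KN(SiMe3)2, THF, −78 °C; then TBSCl, −78 °C to rt
Reagents that add atoms: tert-butyl(chloro)dimethylsilane (TBSCl), CC(C)(C)[Si](C)(C)Cl
Why: Enolate O-silylation: deprotonation of the only enolisable position (the ethyl CH2) should give the (Z)-enolate, as for ethyl ketones with a conjugating acyl substituent, and silylation on oxygen then gives the (1E,3Z)-diene with the methyl group on the outside of the s-cis diene.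

Step 4
Reactants: 5 (2R,5R)-1-[(1E,3Z)-3-{[tert-butyl(dimethyl)silyl]oxy}penta-1,3-dien-1-yl]-2,5-diphenylpyrrolidine; 6 5,6-dihydro-2H-pyran-2-one
Product: 9 (4aR,5S,8aS)-5-methyl-3,4,4a,8a-tetrahydro-1H-isochromene-1,6(5H)-dione, via silyl enol ether cycloadduct 7 (not isolated), via beta-amino ketone 8 (not isolated)
Conditions: PhMe, 85 °C, sealed tube; then 10% aq HF, MeCN, 0 °C to rt
Reagents that add atoms: none
Why: This is a thermal Diels–Alder reaction of a push–pull 1-amino-3-siloxy diene with an unsaturated δ-lactone, the closest known type being the cycloaddition of chiral 1-amino-3-siloxybutadienes with acrylates and cyclic dienophiles followed by loss of the amine to a 4-substituted cyclohexenone. It closes the carbocycle in a concerted, asynchronous, suprafacial [4+2] mode in which the bond from the nucleophilic methyl-bearing diene terminus to the lactone β-carbon (C5–C4a) runs ahead of the bond from the aminated terminus to the α-carbon (C8–C8a), while the lactone ring is kept and becomes cis-fused. C4a and C8a are set cis by the cis alkene locked in the lactone ring, and their absolute sense by the C2-symmetric diphenylpyrrolidine, whose phenyl group on the carbon syn to C2–H of the diene blocks one diene face to the endo-oriented lactone carbonyl. C5 follows from the (Z)-enol ether geometry and C8 from the (E)-enamine geometry in the endo transition state, and both are erased again (C8 in this step, C5 in step 6). The step needs regio-, endo and facial selectivity: the amino and siloxy donors make the methyl-bearing terminus the only nucleophilic end, the cis-disubstituted cyclic dienophile favours endo, and the auxiliary fixes the face; because C8 is erased, the enantiomeric purity of 9 rests on endo and facial control together. Aqueous HF then cleaves the silyl enol ether and the β-amino ketone expels the auxiliary, which is recovered.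

Step 5
Reactants: 9 (4aR,5S,8aS)-5-methyl-3,4,4a,8a-tetrahydro-1H-isochromene-1,6(5H)-dione; 10 [4-(methoxymethoxy)phenyl]boronic acid
Product: 11 (4aR,5S,8R,8aR)-8-[4-(methoxymethoxy)phenyl]-5-methyl-3,4,4a,7,8,8a-hexahydro-1H-isochromene-1,6(5H)-dione
Conditions: [Rh(cod)OH]2 (3 mol %), dioxane/H2O 10:1, 35 °C
Reagents that add atoms: none
Why: Rhodium-catalysed conjugate arylation (Hayashi–Miyaura reaction) under base-free conditions should deliver the aryl group to C8 from the convex face of the cis-fused enone, anti to the C8a–C1 bond, which sets C8 with the aryl trans to the lactone carbonyl.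

Step 6
Reactants: 11 (4aR,5S,8R,8aR)-8-[4-(methoxymethoxy)phenyl]-5-methyl-3,4,4a,7,8,8a-hexahydro-1H-isochromene-1,6(5H)-dione
Product: 12 (4aS,8R,8aS)-8-[4-(methoxymethoxy)phenyl]-5-methyl-1-oxo-3,4,4a,7,8,8a-hexahydro-1H-isochromen-6-yl trifluoromethanesulfonate
Conditions: Tf2O, 2,6-di-tert-butyl-4-methylpyridine, CH2Cl2, 0 °C to rt
Reagents that add atoms: trifluoromethanesulfonic anhydride (Tf2O), O=S(=O)(OS(=O)(=O)C(F)(F)F)C(F)(F)F
Why: Vinyl triflate formation under non-basic conditions (O-triflation, then proton loss from the triflyloxycarbenium ion) should favour the more substituted C5=C6 enol triflate while leaving the lactone and the MOM ether alone; the C5 stereocenter is erased here.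

Step 7
Reactants: 12 (4aS,8R,8aS)-8-[4-(methoxymethoxy)phenyl]-5-methyl-1-oxo-3,4,4a,7,8,8a-hexahydro-1H-isochromen-6-yl trifluoromethanesulfonate
Product: 13 (4aS,8R,8aR)-8-[4-(methoxymethoxy)phenyl]-5-methyl-3,4,4a,7,8,8a-hexahydro-1H-isochromen-1-one
Conditions: Pd(OAc)2 (5 mol %), PPh3, HCO2H, Et3N, DMF, 60 °C
Reagents that add atoms: none
Why: Palladium-catalysed formate reduction of a vinyl triflate (oxidative addition to zerovalent palladium, formate-to-hydride exchange, reductive elimination) should replace OTf by H with the C5=C6 bond held in place; no stereocenter is touched.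

Step 8
Reactants: 14 benzene-1,3,5-triol (phloroglucinol)
Product: 15 1,3,5-tris(methoxymethoxy)benzene
Conditions: MOMCl, i-Pr2NEt, CH2Cl2, 0 °C to rt
Reagents that add atoms: chloromethyl methyl ether (MOMCl), COCCl
Why: Williamson-type O-alkylation of the three phenols should give the tris-acetal, whose MOM groups later direct lithiation and come off under mild acid.

Step 9
Reactants: 13 (4aS,8R,8aR)-8-[4-(methoxymethoxy)phenyl]-5-methyl-3,4,4a,7,8,8a-hexahydro-1H-isochromen-1-one; 15 1,3,5-tris(methoxymethoxy)benzene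
Product: 17 {(1R,2S,6R)-2-(2-hydroxyethyl)-6-[4-(methoxymethoxy)phenyl]-3-methylcyclohex-3-en-1-yl}[2,4,6-tris(methoxymethoxy)phenyl]methanone, via aryllithium 16 (not isolated)
Conditions: 15, n-BuLi, THF, 0 °C; then 13, −78 °C; then H2O
Reagents that add atoms: none
Why: Directed ortho-lithiation between two MOM ethers, followed by acyl substitution at the lactone carbonyl, should give the ketone and free the side-chain alcohol, the two ortho substituents of the aryl group preventing a second addition; C1, C2 and C6 are not touched.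

Step 10
Reactants: 17 {(1R,2S,6R)-2-(2-hydroxyethyl)-6-[4-(methoxymethoxy)phenyl]-3-methylcyclohex-3-en-1-yl}[2,4,6-tris(methoxymethoxy)phenyl]methanone
Product: 18 2-{(1S,5R,6R)-5-[4-(methoxymethoxy)phenyl]-2-methyl-6-[2,4,6-tris(methoxymethoxy)benzoyl]cyclohex-2-en-1-yl}acetaldehyde
Conditions: DMP, pyridine, CH2Cl2, 0 °C to rt
Reagents that add atoms: none
Why: Buffered hypervalent-iodine oxidation should convert the primary alcohol (drawn from any hemiketal form through the open hydroxy ketone) into the aldehyde without epimerising the centre next to the hindered ketone.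

Step 11
Reactants: 18 2-{(1S,5R,6R)-5-[4-(methoxymethoxy)phenyl]-2-methyl-6-[2,4,6-tris(methoxymethoxy)benzoyl]cyclohex-2-en-1-yl}acetaldehyde; 19 triphenyl(propan-2-yl)phosphonium iodide
Product: 21 {(1R,2S,6R)-6-[4-(methoxymethoxy)phenyl]-3-methyl-2-(3-methylbut-2-en-1-yl)cyclohex-3-en-1-yl}[2,4,6-tris(methoxymethoxy)phenyl]methanone, via isopropylidene ylide 20 (not isolated)
Conditions: 19, n-BuLi, THF, 0 °C; then 18, −78 °C to rt
Reagents that add atoms: none
Why: Wittig olefination with the non-stabilised isopropylidene ylide should turn the aldehyde into the trisubstituted alkene of the prenyl group, while the di-ortho-substituted aryl ketone is too hindered to react; no stereocenter is formed.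

Step 12
Reactants: 21 {(1R,2S,6R)-6-[4-(methoxymethoxy)phenyl]-3-methyl-2-(3-methylbut-2-en-1-yl)cyclohex-3-en-1-yl}[2,4,6-tris(methoxymethoxy)phenyl]methanone
Product: 22 {(1R,2S,6R)-6-(4-hydroxyphenyl)-3-methyl-2-(3-methylbut-2-en-1-yl)cyclohex-3-en-1-yl}(2,4,6-trihydroxyphenyl)methanone
Conditions: 3 M HCl in MeOH, 40 °C
Reagents that add atoms: none
Why: Acid-catalysed acetal exchange with methanol should remove all four MOM groups under conditions that leave the two trisubstituted alkenes and the three stereocenters intact.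

**Compound list**
1 | pent-1-yn-3-ol (racemic) | CCC(O)C#C | starting material
2 | pent-1-yn-3-one | CCC(=O)C#C | intermediate
3 | (2R,5R)-2,5-diphenylpyrrolidine | N1[C@@H](c2ccccc2)CC[C@@H]1c1ccccc1 | starting material
4 | (E)-1-[(2R,5R)-2,5-diphenylpyrrolidin-1-yl]pent-1-en-3-one | CCC(=O)/C=C/N1[C@@H](c2ccccc2)CC[C@@H]1c1ccccc1 | intermediate
5 | (2R,5R)-1-[(1E,3Z)-3-{[tert-butyl(dimethyl)silyl]oxy}penta-1,3-dien-1-yl]-2,5-diphenylpyrrolidine | C/C=C(O[Si](C)(C)C(C)(C)C)/C=C/N1[C@@H](c2ccccc2)CC[C@@H]1c1ccccc1 | intermediate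
6 | 5,6-dihydro-2H-pyran-2-one | O=C1C=CCCO1 | starting material
7 | (4aR,5S,8S,8aR)-6-{[tert-butyl(dimethyl)silyl]oxy}-8-[(2R,5R)-2,5-diphenylpyrrolidin-1-yl]-5-methyl-3,4,4a,5,8,8a-hexahydro-1H-isochromen-1-one (cycloadduct, formed in the flask in step 4) | O=C1OCC[C@@H]2[C@H](C)C(O[Si](C)(C)C(C)(C)C)=C[C@H](N3[C@@H](c4ccccc4)CC[C@@H]3c5ccccc5)[C@@H]21 | intermediate
8 | (4aR,5S,8S,8aR)-8-[(2R,5R)-2,5-diphenylpyrrolidin-1-yl]-5-methyl-3,4,4a,7,8,8a-hexahydro-1H-isochromene-1,6(5H)-dione (formed in the flask in step 4) | O=C1OCC[C@@H]2[C@H](C)C(=O)C[C@H](N3[C@@H](c4ccccc4)CC[C@@H]3c5ccccc5)[C@@H]21 | intermediate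
9 | (4aR,5S,8aS)-5-methyl-3,4,4a,8a-tetrahydro-1H-isochromene-1,6(5H)-dione (cis-fused enone lactone; C5 as formed, erased in step 6) | O=C1OCC[C@@H]2[C@H](C)C(=O)C=C[C@@H]21 | intermediate
10 | [4-(methoxymethoxy)phenyl]boronic acid | COCOc1ccc(B(O)O)cc1 | starting material
11 | (4aR,5S,8R,8aR)-8-[4-(methoxymethoxy)phenyl]-5-methyl-3,4,4a,7,8,8a-hexahydro-1H-isochromene-1,6(5H)-dione | O=C1OCC[C@@H]2[C@H](C)C(=O)C[C@@H](c3ccc(OCOC)cc3)[C@@H]21 | intermediate
12 | (4aS,8R,8aS)-8-[4-(methoxymethoxy)phenyl]-5-methyl-1-oxo-3,4,4a,7,8,8a-hexahydro-1H-isochromen-6-yl trifluoromethanesulfonate | O=C1OCC[C@@H]2C(C)=C(OS(=O)(=O)C(F)(F)F)C[C@@H](c3ccc(OCOC)cc3)[C@@H]21 | intermediate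
13 | (4aS,8R,8aR)-8-[4-(methoxymethoxy)phenyl]-5-methyl-3,4,4a,7,8,8a-hexahydro-1H-isochromen-1-one | O=C1OCC[C@@H]2C(C)=CC[C@@H](c3ccc(OCOC)cc3)[C@@H]21 | intermediate
14 | benzene-1,3,5-triol (phloroglucinol) | Oc1cc(O)cc(O)c1 | starting material
15 | 1,3,5-tris(methoxymethoxy)benzene | COCOc1cc(OCOC)cc(OCOC)c1 | intermediate
16 | [2,4,6-tris(methoxymethoxy)phenyl]lithium (formed in the flask in step 9) | [Li]c1c(OCOC)cc(OCOC)cc1OCOC | intermediate
17 | {(1R,2S,6R)-2-(2-hydroxyethyl)-6-[4-(methoxymethoxy)phenyl]-3-methylcyclohex-3-en-1-yl}[2,4,6-tris(methoxymethoxy)phenyl]methanone | OCC[C@@H]1C(C)=CC[C@@H](c2ccc(OCOC)cc2)[C@@H]1C(=O)c1c(OCOC)cc(OCOC)cc1OCOC | intermediate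
18 | 2-{(1S,5R,6R)-5-[4-(methoxymethoxy)phenyl]-2-methyl-6-[2,4,6-tris(methoxymethoxy)benzoyl]cyclohex-2-en-1-yl}acetaldehyde | O=CC[C@@H]1C(C)=CC[C@@H](c2ccc(OCOC)cc2)[C@@H]1C(=O)c1c(OCOC)cc(OCOC)cc1OCOC | intermediate
19 | triphenyl(propan-2-yl)phosphonium iodide | CC(C)[P+](c1ccccc1)(c1ccccc1)c1ccccc1.[I-] | starting material
20 | triphenyl(propan-2-ylidene)phosphorane (isopropylidene ylide, formed in the flask in step 11) | CC(C)=P(c1ccccc1)(c1ccccc1)c1ccccc1 | intermediate
21 | {(1R,2S,6R)-6-[4-(methoxymethoxy)phenyl]-3-methyl-2-(3-methylbut-2-en-1-yl)cyclohex-3-en-1-yl}[2,4,6-tris(methoxymethoxy)phenyl]methanone | CC(C)=CC[C@@H]1C(C)=CC[C@@H](c2ccc(OCOC)cc2)[C@@H]1C(=O)c1c(OCOC)cc(OCOC)cc1OCOC | intermediate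
22 | {(1R,2S,6R)-6-(4-hydroxyphenyl)-3-methyl-2-(3-methylbut-2-en-1-yl)cyclohex-3-en-1-yl}(2,4,6-trihydroxyphenyl)methanone | CC(C)=CC[C@@H]1C(C)=CC[C@@H](c2ccc(O)cc2)[C@@H]1C(=O)c1c(O)cc(O)cc1O | target

Total step count: 12. Longest linear sequence: 11 steps (steps 1–7 and 9–12; step 8 is a one-step side branch).

**Steps most likely to fail**

Step 4. The unactivated, s-trans-locked lactone may react too slowly with the C4-substituted diene, so that the diene decomposes, and endo and facial selectivity may erode at the temperature needed. The fallback sets out from 6 and returns at 9 under catalyst control. Commercial pent-1-en-3-one would be silylated (i-Pr3SiOTf, Et3N) to the acid-tolerant 2-siloxy diene (Z)-(penta-1,3-dien-3-yloxy)tri(propan-2-yl)silane F1. Its Diels–Alder reaction with 6 would be run in CH2Cl2 at low temperature under a chiral o-tolyl oxazaborolidinium triflimide (from the α,α-diphenylprolinol-derived oxazaborolidine and HNTf2, antipode chosen for the required face). The siloxy-activated terminus again bonds to the lactone β-carbon, which should give the cis-fused silyl enol ether (4aR,5S,8aS)-5-methyl-6-{[tri(propan-2-yl)silyl]oxy}-3,4,4a,5,8,8a-hexahydro-1H-isochromen-1-one F2. Saegusa–Ito dehydrosilylation with Pd(OAc)2 in MeCN would then install the C7=C8 double bond and give 9.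

Step 6. Proton loss toward C7 instead of C5 would give the regioisomeric triflate. The fallback sets out from 11 and returns at 13, bypassing 12. Bromination through the acid-equilibrated enol (pyridinium tribromide, THF, 0 °C) places bromine on the more substituted α-carbon and should give the bromo ketone (4aS,8R,8aS)-5-bromo-8-[4-(methoxymethoxy)phenyl]-5-methyl-3,4,4a,7,8,8a-hexahydro-1H-isochromene-1,6(5H)-dione F3 (C5 epimers immaterial). NaBH4 reduction would give the bromohydrin (4aS,8R,8aS)-5-bromo-6-hydroxy-8-[4-(methoxymethoxy)phenyl]-5-methyloctahydro-1H-isochromen-1-one F4. Zinc-mediated reductive elimination (Zn, AcOH, rt) then forms the C5=C6 alkene only between the two functionalised carbons.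

Step 9. The hindered aryllithium may deprotonate the lactone α-position instead of adding to the carbonyl, returning or epimerising the lactone. The fallback sets out from 13 and returns at 18, bypassing 17. Reduction with i-Bu2AlH (CH2Cl2, −78 °C) would give the lactol (4aS,8R,8aR)-8-[4-(methoxymethoxy)phenyl]-5-methyl-3,4,4a,7,8,8a-hexahydro-1H-isochromen-1-ol F5. Its open hydroxy aldehyde form should accept excess aryllithium 16 readily to give the diol {(1R,2S,6R)-2-(2-hydroxyethyl)-6-[4-(methoxymethoxy)phenyl]-3-methylcyclohex-3-en-1-yl}[2,4,6-tris(methoxymethoxy)phenyl]methanol F6. Double oxidation with DMP then gives keto aldehyde 18 directly.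

Further compounds
F1 | step 4 | (Z)-(penta-1,3-dien-3-yloxy)tri(propan-2-yl)silane | C/C=C(O[Si](C(C)C)(C(C)C)C(C)C)/C=C
F2 | step 4 | (4aR,5S,8aS)-5-methyl-6-{[tri(propan-2-yl)silyl]oxy}-3,4,4a,5,8,8a-hexahydro-1H-isochromen-1-one | O=C1OCC[C@@H]2[C@H](C)C(O[Si](C(C)C)(C(C)C)C(C)C)=CC[C@@H]21
F3 | step 6 | (4aS,8R,8aS)-5-bromo-8-[4-(methoxymethoxy)phenyl]-5-methyl-3,4,4a,7,8,8a-hexahydro-1H-isochromene-1,6(5H)-dione (C5 epimers) | O=C1OCC[C@@H]2C(C)(Br)C(=O)C[C@@H](c3ccc(OCOC)cc3)[C@@H]21
F4 | step 6 | (4aS,8R,8aS)-5-bromo-6-hydroxy-8-[4-(methoxymethoxy)phenyl]-5-methyloctahydro-1H-isochromen-1-one (C5 and C6 epimers) | O=C1OCC[C@@H]2C(C)(Br)C(O)C[C@@H](c3ccc(OCOC)cc3)[C@@H]21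
F5 | step 9 | (4aS,8R,8aR)-8-[4-(methoxymethoxy)phenyl]-5-methyl-3,4,4a,7,8,8a-hexahydro-1H-isochromen-1-ol (anomers) | OC1OCC[C@@H]2C(C)=CC[C@@H](c3ccc(OCOC)cc3)[C@@H]21
F6 | step 9 | {(1R,2S,6R)-2-(2-hydroxyethyl)-6-[4-(methoxymethoxy)phenyl]-3-methylcyclohex-3-en-1-yl}[2,4,6-tris(methoxymethoxy)phenyl]methanol (carbinol epimers) | OCC[C@@H]1C(C)=CC[C@@H](c2ccc(OCOC)cc2)[C@@H]1C(O)c1c(OCOC)cc(OCOC)cc1OCOC
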